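**Strategy.** Ring B (oxepene: O, C2, C3, C4, C5, C6, C7) shares C6–C7 with ring A (bromocyclohexane: C6–C11), and the C6–C5 bond and the C7–O bond sit on the same face of ring A. This cis C–C/C–O pair is the footprint of a CH2CO2 unit, so the route rests on disconnecting C5–C6 and C7–O to acetic acid and the C6=C7 alkene of (S)-4-bromo-1,3,3-trimethylcyclohexene. One Mn(OAc)3 lactone annulation forms both bonds, the γ-lactone and both ring-fusion stereocentres. The lactone carbonyl (C4) is then homologated to a C3 vinylsilane and ring B is closed at C2–C3 through an oxocarbenium ion built on the C7 oxygen.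

Key step: step 5

Atom labels follow the target: ring B = O, C2–C7; ring A = C6–C11; C1 = CH2Br carbon; C12 = CH2OH carbon.
Remark: lactol 11 and bromoacetal 23 are carried as mixtures at the acetal carbon, because that centre is lost in steps 7 and 12.

Step 1
Reactants: 1 4-methylanisole
Product: 3 4-methylcyclohex-3-en-1-one, via 1-methoxy-4-methylcyclohexa-1,4-diene 2 (not isolated)
Conditions: Li, NH3(l), THF, t-BuOH, −78 → −33 °C; then (CO2H)2 (cat.), MeOH–H2O, rt
Reagents that add atoms: water, O
Why: Birch reduction leaves the methoxy and methyl groups on the two remaining double bonds, and mild enol ether hydrolysis should release the β,γ-unsaturated ketone without migration of the C3=C4 bond; no stereocentre is formed.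

Step 2
Reactants: 3 4-methylcyclohex-3-en-1-one; 4 iodomethane
Product: 6 2,2,4-trimethylcyclohex-3-en-1-one, via 2,4-dimethylcyclohex-3-en-1-one 5 (not isolated)
Conditions: KOt-Bu (2.2 equiv), MeI (2.5 equiv), t-BuOH–THF, 0 °C → rt
Reagents that add atoms: iodomethane, CI
Why: Deconjugative α,α-dialkylation of an extended dienolate: the C2 hydrogens are both α to the carbonyl and allylic, so they are removed in preference to those at C6 and the dienolate is methylated twice at its α-carbon, which installs the quaternary carbon and keeps the alkene at C3=C4; no stereocentre is formed.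

Step 3
Reactants: 6 2,2,4-trimethylcyclohex-3-en-1-one
Product: 7 (1R)-2,2,4-trimethylcyclohex-3-en-1-ol
Conditions: (S)-Me-CBS oxazaborolidine [(S)-1-methyl-3,3-diphenyltetrahydro-1H,3H-pyrrolo[1,2-c][1,3,2]oxazaborole] (0.2 equiv), catecholborane (1.5 equiv), toluene, −78 → −40 °C; then MeOH, aq. NaOH
Reagents that add atoms: none
Why: Corey–Bakshi–Shibata reduction: the oxazaborolidine treats the quaternary C2 side as the large and the C6 methylene as the small ketone substituent, so hydride from coordinated catecholborane should be delivered to the face that gives the R carbinol, and catecholborane leaves the trisubstituted alkene untouched.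

Step 4
Reactants: 7 (1R)-2,2,4-trimethylcyclohex-3-en-1-ol
Product: 8 (4S)-4-bromo-1,3,3-trimethylcyclohex-1-ene
Conditions: CBr4, PPh3, CH2Cl2, 0 °C → rt
Reagents that add atoms: carbon tetrabromide, BrC(Br)(Br)Br
Why: Appel reaction: bromide displaces the oxyphosphonium group by SN2 with inversion (1R alcohol to 4S bromide), and the mild, non-ionising conditions are chosen to hold back methyl shift and elimination at this neopentylic centre.

Step 5
Reactants: 8 (4S)-4-bromo-1,3,3-trimethylcyclohex-1-ene; 9 acetic acid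
Product: 10 (3aR,5S,7aS)-5-bromo-4,4,7a-trimethylhexahydro-1-benzofuran-2(3H)-one
Conditions: Mn(OAc)3·2H2O (2.5 equiv), KOAc, AcOH–Ac2O, 100 °C, N2
Reagents that add atoms: acetic acid, CC(=O)O
Why: Trivalent manganese enolises a bound acetate and releases the electrophilic carboxymethyl radical, which adds to C6, the less substituted alkene carbon, to leave the tertiary C7 radical; a second Mn(OAc)3 oxidises this to the cation, which the pendant carboxylate captures. The closest known reaction type is the manganese triacetate γ-lactone annulation of alkenes with acetic acid. The one ring formed, the γ-lactone, closes by 5-exo attack of the carboxylate oxygen on C7, and a five-membered ring made this way can only be cis-fused, so C7 is fixed by C6. C6 is set by the face of radical attack: in the half-chair with bromine equatorial the pseudoaxial C11 methyl lies on the bromine face, so the radical should enter from the opposite face, trans to bromine. The step needs regioselectivity (secured by the trisubstituted alkene, which places radical and cation at tertiary C7), chemoselectivity (the neopentylic C10–Br bond resists acetate) and this facial preference.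

Step 6
Reactants: 10 (3aR,5S,7aS)-5-bromo-4,4,7a-trimethylhexahydro-1-benzofuran-2(3H)-one
Product: 11 (3aR,5S,7aS)-5-bromo-4,4,7a-trimethyloctahydro-1-benzofuran-2-ol
Conditions: i-Bu2AlH (1.1 equiv), CH2Cl2, −78 °C; aq. potassium sodium tartrate
Reagents that add atoms: none
Why: Partial reduction of a γ-lactone with i-Bu2AlH at −78 °C stops at the aluminium hemiacetal, which gives the lactol on work-up; the neopentylic bromide and the three stereocentres are not touched.

Step 7
Reactants: 11 (3aR,5S,7aS)-5-bromo-4,4,7a-trimethyloctahydro-1-benzofuran-2-ol; 12 dimethyl (1-diazo-2-oxopropyl)phosphonate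
Product: 13 (1S,2R,4S)-4-bromo-1,3,3-trimethyl-2-(prop-2-yn-1-yl)cyclohexan-1-ol
Conditions: K2CO3, MeOH, 0 °C → rt
Reagents that add atoms: dimethyl (1-diazo-2-oxopropyl)phosphonate, COP(=O)(OC)C(=[N+]=[N-])C(C)=O
Why: Seyferth–Gilbert homologation in the Ohira–Bestmann form: the lactol is in equilibrium with the hydroxy aldehyde, which is intercepted by the diazomethylphosphonate anion released from 12 by methanolysis, giving the terminal alkyne (C3 added) and freeing the C7 hydroxyl under mild carbonate conditions.

Step 8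
Reactants: 13 (1S,2R,4S)-4-bromo-1,3,3-trimethyl-2-(prop-2-yn-1-yl)cyclohexan-1-ol
Product: 16 (1S,2R,4S)-4-bromo-1,3,3-trimethyl-2-[3-(trimethylsilyl)prop-2-yn-1-yl]cyclohexan-1-ol, via dilithium alkoxide acetylide 14 (not isolated), via O,C-bis(trimethylsilyl) ether 15 (not isolated)
Conditions: LiN(i-Pr)2 (2.2 equiv), THF, −78 °C; Me3SiCl (2.5 equiv), −78 → 0 °C; then 1 M HCl, THF, 0 °C
Reagents that add atoms: chlorotrimethylsilane, C[Si](C)(C)Cl
Why: Silylation of a lithium acetylide: the amide base removes the alkyne and hydroxyl protons without halogen–metal exchange at C10, Me3SiCl caps both anions, and dilute acid cleaves only the labile O–Si bond.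

Step 9
Reactants: 16 (1S,2R,4S)-4-bromo-1,3,3-trimethyl-2-[3-(trimethylsilyl)prop-2-yn-1-yl]cyclohexan-1-ol; 17 formaldehyde (used as paraformaldehyde)
Product: 20 (1S,2R,4S)-4-bromo-2-[(2Z)-4-hydroxy-3-(trimethylsilyl)but-2-en-1-yl]-1,3,3-trimethylcyclohexan-1-ol, via (Z)-alkenyl(diisobutyl)alane 18 (not isolated), via lithium alkenyl(methyl)diisobutylalanate 19 (not isolated)
Conditions: i-Bu2AlH (2.5 equiv), Et2O, 0 → 35 °C; MeLi (2.5 equiv), 0 °C; (CH2O)n, 0 °C → rt; aq. potassium sodium tartrate
Reagents that add atoms: formaldehyde (as paraformaldehyde), C=O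
Why: Hydroalumination of a 1-silylalkyne in ether is a cis addition that puts aluminium on the silicon-bearing carbon C3 and hydrogen on C4, and the derived alanate is hydroxymethylated by formaldehyde with retention (hydroalumination–alanate alkylation), which should give the Z vinylsilane with silicon cis to C5.

Step 10
Reactants: 20 (1S,2R,4S)-4-bromo-2-[(2Z)-4-hydroxy-3-(trimethylsilyl)but-2-en-1-yl]-1,3,3-trimethylcyclohexan-1-ol
Product: 21 (2Z)-4-[(1R,3S,6S)-3-bromo-6-hydroxy-2,2,6-trimethylcyclohexyl]-2-(trimethylsilyl)but-2-en-1-yl acetate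
Conditions: Ac2O (1.2 equiv), pyridine, 4-(dimethylamino)pyridine (cat.), CH2Cl2, 0 °C
Reagents that add atoms: acetic anhydride, CC(=O)OC(C)=O
Why: Amine-catalysed acetylation is selective for the primary allylic hydroxyl over the hindered tertiary C7 hydroxyl, and the acetate masks C12–OH for the next two steps.

Step 11
Reactants: 21 (2Z)-4-[(1R,3S,6S)-3-bromo-6-hydroxy-2,2,6-trimethylcyclohexyl]-2-(trimethylsilyl)but-2-en-1-yl acetate; 22 2-methoxyethyl vinyl ether
Product: 23 (2Z)-4-{(1R,3S,6S)-3-bromo-6-[2-bromo-1-(2-methoxyethoxy)ethoxy]-2,2,6-trimethylcyclohexyl}-2-(trimethylsilyl)but-2-en-1-yl acetate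
Conditions: 22 (excess), N-bromosuccinimide, CH2Cl2, −40 → 0 °C
Reagents that add atoms: N-bromosuccinimide, O=C1CCC(=O)N1Br; 2-methoxyethyl vinyl ether, C=COCCOC
Why: Bromoacetalisation (haloetherification of an enol ether): N-bromosuccinimide brominates the electron-rich vinyl ether far faster than the vinylsilane, and the resulting α-bromo oxocarbenium ion is captured by the tertiary C7 hydroxyl, which brings in C1 and C2; the new acetal centre is formed as a mixture that is erased in step 12.

Step 12
Reactants: 23 (2Z)-4-{(1R,3S,6S)-3-bromo-6-[2-bromo-1-(2-methoxyethoxy)ethoxy]-2,2,6-trimethylcyclohexyl}-2-(trimethylsilyl)but-2-en-1-yl acetate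
Product: 24 [(2R,5aR,7S,9aS)-7-bromo-2-(bromomethyl)-6,6,9a-trimethyl-2,5,5a,6,7,8,9,9a-octahydro-1-benzoxepin-3-yl]methyl acetate
Conditions: SnCl4 (2.5 equiv), 2,6-di-tert-butyl-4-methylpyridine (0.5 equiv), CH2Cl2, −78 → 0 °C
Reagents that add atoms: none
Why: Acetal–vinylsilane cyclisation (vinylsilane-terminated oxocarbenium cyclisation): SnCl4 chelates and removes the 2-methoxyethoxy group, the E oxocarbenium ion is attacked by C3 ipso to silicon in a seven-membered closure, loss of the silyl group from the β-silyl cation keeps the C3=C4 bond, and C2 is set by a chair-like transition state with CH2Br and the C7 methyl both pseudo-equatorial on the forming ring, that is cis to each other (2R).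

Step 13
Reactants: 24 [(2R,5aR,7S,9aS)-7-bromo-2-(bromomethyl)-6,6,9a-trimethyl-2,5,5a,6,7,8,9,9a-octahydro-1-benzoxepin-3-yl]methyl acetate
Product: 25 [(2R,5aR,7S,9aS)-7-bromo-2-(bromomethyl)-6,6,9a-trimethyl-2,5,5a,6,7,8,9,9a-octahydro-1-benzoxepin-3-yl]methanol
Conditions: i-Bu2AlH (2.5 equiv), CH2Cl2, −78 °C; aq. potassium sodium tartrate
Reagents that add atoms: none
Why: Reductive ester cleavage with i-Bu2AlH at −78 °C frees the C12 alcohol without alkoxide base, which could otherwise close C12–O onto the C1 bromide; neither alkyl bromide reacts with the hydride at this temperature.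

**Compound list**

1 | 4-methylanisole | COc1ccc(C)cc1 | starting material
2 | 1-methoxy-4-methylcyclohexa-1,4-diene | COC1=CCC(C)=CC1 | intermediate
3 | 4-methylcyclohex-3-en-1-one | CC1=CCC(=O)CC1 | intermediate
4 | iodomethane | CI | starting material
5 | 2,4-dimethylcyclohex-3-en-1-one (racemic) | CC1=CC(C)C(=O)CC1 | intermediate
6 | 2,2,4-trimethylcyclohex-3-en-1-one | CC1=CC(C)(C)C(=O)CC1 | intermediate
7 | (1R)-2,2,4-trimethylcyclohex-3-en-1-ol | CC1(C)C=C(C)CC[C@H]1O | intermediate
8 | (4S)-4-bromo-1,3,3-trimethylcyclohex-1-ene | CC1(C)C=C(C)CC[C@@H]1Br | intermediate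
9 | acetic acid | CC(=O)O | starting material
10 | (3aR,5S,7aS)-5-bromo-4,4,7a-trimethylhexahydro-1-benzofuran-2(3H)-one (cis-fused bromo γ-lactone) | CC1(C)[C@H]2CC(=O)O[C@@]2(C)CC[C@@H]1Br | intermediate
11 | (3aR,5S,7aS)-5-bromo-4,4,7a-trimethyloctahydro-1-benzofuran-2-ol (lactol, both anomers) | CC1(C)[C@H]2CC(O)O[C@@]2(C)CC[C@@H]1Br | intermediate
12 | dimethyl (1-diazo-2-oxopropyl)phosphonate | COP(=O)(OC)C(=[N+]=[N-])C(C)=O | starting material
13 | (1S,2R,4S)-4-bromo-1,3,3-trimethyl-2-(prop-2-yn-1-yl)cyclohexan-1-ol | CC1(C)[C@@H](CC#C)[C@@](C)(O)CC[C@@H]1Br | intermediate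
14 | dilithium salt of 13 (lithium alkoxide at C7, lithium acetylide at C3) | CC1(C)[C@@H](CC#C[Li])[C@@](C)(O[Li])CC[C@@H]1Br | intermediate
15 | O,C-bis(trimethylsilyl) derivative of 13 (C7–OSiMe3, C3–SiMe3) | CC1(C)[C@@H](CC#C[Si](C)(C)C)[C@@](C)(O[Si](C)(C)C)CC[C@@H]1Br | intermediate
16 | (1S,2R,4S)-4-bromo-1,3,3-trimethyl-2-[3-(trimethylsilyl)prop-2-yn-1-yl]cyclohexan-1-ol | CC1(C)[C@@H](CC#C[Si](C)(C)C)[C@@](C)(O)CC[C@@H]1Br | intermediate
17 | formaldehyde (used as paraformaldehyde) | C=O | starting material
18 | (Z)-alkenylalane from 16: Al(i-Bu)2 and SiMe3 on C3, H on C4 cis to aluminium, C7 oxygen as diisobutylaluminium alkoxide | CC1(C)[C@@H](C/C=C(/[Al](CC(C)C)CC(C)C)[Si](C)(C)C)[C@@](C)(O[Al](CC(C)C)CC(C)C)CC[C@@H]1Br | intermediate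
19 | lithium alkenyl(methyl)diisobutylalanate derived from 18 | [Li+].CC1(C)[C@@H](C/C=C(/[Al-](C)(CC(C)C)CC(C)C)[Si](C)(C)C)[C@@](C)(O[Al](CC(C)C)CC(C)C)CC[C@@H]1Br | intermediate
20 | (1S,2R,4S)-4-bromo-2-[(2Z)-4-hydroxy-3-(trimethylsilyl)but-2-en-1-yl]-1,3,3-trimethylcyclohexan-1-ol | CC1(C)[C@@H](C/C=C(/CO)[Si](C)(C)C)[C@@](C)(O)CC[C@@H]1Br | intermediate
21 | (2Z)-4-[(1R,3S,6S)-3-bromo-6-hydroxy-2,2,6-trimethylcyclohexyl]-2-(trimethylsilyl)but-2-en-1-yl acetate | CC1(C)[C@@H](C/C=C(/COC(C)=O)[Si](C)(C)C)[C@@](C)(O)CC[C@@H]1Br | intermediate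
22 | 2-methoxyethyl vinyl ether | C=COCCOC | starting material
23 | (2Z)-4-{(1R,3S,6S)-3-bromo-6-[2-bromo-1-(2-methoxyethoxy)ethoxy]-2,2,6-trimethylcyclohexyl}-2-(trimethylsilyl)but-2-en-1-yl acetate (both acetal epimers) | CC1(C)[C@@H](C/C=C(/COC(C)=O)[Si](C)(C)C)[C@@](C)(OC(CBr)OCCOC)CC[C@@H]1Br | intermediate
24 | [(2R,5aR,7S,9aS)-7-bromo-2-(bromomethyl)-6,6,9a-trimethyl-2,5,5a,6,7,8,9,9a-octahydro-1-benzoxepin-3-yl]methyl acetate | CC1(C)[C@H]2CC=C(COC(C)=O)[C@H](CBr)O[C@@]2(C)CC[C@@H]1Br | intermediate
25 | [(2R,5aR,7S,9aS)-7-bromo-2-(bromomethyl)-6,6,9a-trimethyl-2,5,5a,6,7,8,9,9a-octahydro-1-benzoxepin-3-yl]methanol | CC1(C)[C@H]2CC=C(CO)[C@H](CBr)O[C@@]2(C)CC[C@@H]1Br | target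

**Step count.** Total steps: 13. Longest linear sequence: 13 steps (1 → 25).

**Three steps most likely to fail**

1. Step 5 (key step). Process at risk: radical addition at C6 beside the quaternary C11 may be slow, so that allylic acetoxylation at C8, ionisation of the C10–Br bond at 100 °C or attack syn to bromine compete. Fallback: setting out from 8, iodoacetic acid is added by an iodine-atom-transfer radical chain (Et3B, air, ambient temperature, no oxidant), which should give 2-[(1R,3S)-3-bromo-6-iodo-2,2,6-trimethylcyclohexyl]acetic acid F1. Brief warming with NaHCO3 lets the carboxylate displace the tertiary iodide to close the same cis-fused ring, and the route is rejoined at lactone 10.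

2. Step 12. Process at risk: ionisation at the tertiary C7–O bond instead of at the methoxyethoxy group, protodesilylation, or closure through the ring-flipped transition state (bromine axial), which would give the C2 epimer; the preference between the two chair-like closures is not secure. Fallback: setting out from lactol 11, Wittig methylenation (Ph3P=CH2) should give (1S,2R,4S)-4-bromo-1,3,3-trimethyl-2-(prop-2-en-1-yl)cyclohexan-1-ol F2. Bromoacetalisation with 22 and N-bromosuccinimide should give its 2-bromo-1-(2-methoxyethoxy)ethyl ether F3. BF3·OEt2-promoted substitution of the acetal by potassium trifluoro[3-(acetyloxy)prop-1-en-2-yl]borate should then give the open-chain ether 2-[(1R)-2-bromo-1-{[(1S,2R,4S)-4-bromo-1,3,3-trimethyl-2-(prop-2-en-1-yl)cyclohexyl]oxy}ethyl]prop-2-en-1-yl acetate F4, whose C2 epimers can be separated before any ring is closed. Ring-closing metathesis with second-generation Grubbs catalyst then forms C3=C4 without touching C2 and returns to 24.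

3. Step 4. Process at risk: ionisation of the neopentylic oxyphosphonium ion with methyl shift, ring contraction or elimination to the diene instead of SN2 displacement. Fallback: setting out from 7, the alcohol is first converted at −78 °C into (1R)-2,2,4-trimethylcyclohex-3-en-1-yl trifluoromethanesulfonate F5 (Tf2O, 2,6-lutidine, CH2Cl2). This preformed sulfonate is then displaced with inversion by Bu4NBr in toluene at low temperature, returning to 8. Activation and displacement are thereby separated and no phosphonium ion pair is involved.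

**Further compounds**

F1 | step 5 | 2-[(1R,3S)-3-bromo-6-iodo-2,2,6-trimethylcyclohexyl]acetic acid (mixture at the iodide carbon) | CC1(C)[C@@H](CC(O)=O)C(C)(I)CC[C@@H]1Br
F2 | step 12 | (1S,2R,4S)-4-bromo-1,3,3-trimethyl-2-(prop-2-en-1-yl)cyclohexan-1-ol | CC1(C)[C@@H](CC=C)[C@@](C)(O)CC[C@@H]1Br
F3 | step 12 | 2-bromo-1-(2-methoxyethoxy)ethyl ether of F2 (both acetal epimers) | CC1(C)[C@@H](CC=C)[C@@](C)(OC(CBr)OCCOC)CC[C@@H]1Br
F4 | step 12 | 2-[(1R)-2-bromo-1-{[(1S,2R,4S)-4-bromo-1,3,3-trimethyl-2-(prop-2-en-1-yl)cyclohexyl]oxy}ethyl]prop-2-en-1-yl acetate | CC1(C)[C@@H](CC=C)[C@@](C)(O[C@@H](CBr)C(=C)COC(C)=O)CC[C@@H]1Br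
F5 | step 4 | (1R)-2,2,4-trimethylcyclohex-3-en-1-yl trifluoromethanesulfonate | CC1(C)C=C(C)CC[C@H]1OS(=O)(=O)C(F)(F)F
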